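The numbers in the tables are simulated for substances that don't exist, and the scatter is random.

The vessel is closed, stirred and isothermal, and two chemists read its two earlier runs differently.

| flask | starting material | coupling partner | second substrate | third substrate | temperature | remark | time |
|---|---|---|---|---|---|---|---|
| Sunday's | 42 mM | 1 equiv | 2 equiv | 1 equiv | 50 °C | the very flask that is asked about, followed so far |  |
| Friday's | 42 mM | 1 equiv | 3 equiv | 1 equiv | 45 °C | run made earlier |  |
| flask | 42 mM | 1.00 equiv | 2.00 equiv | 1.00 equiv | 50 °C |  | 6.0 min |

- Sunday's (time / min: target / %, starting material / %): 0.667: 8.5, 91.6; 1.33: 13.6, 86.4; 2.00: 16.9, 82.3; 3.00: 19.9, 78.2; 4.00: 21.4, 75.8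
- Friday's (time / min: target / %, starting material / %): 0.200: 1.8, 98.3; 0.667: 5.7, 93.9; 1.00: 8.8, 91.2; 1.50: 11.8, 87.8; 2.50: 15.4, 83.6

(scatter of a reading: 0.3 percentage points)

- removed target is counted in
- what was read earlier has a scatter of 0.3 percentage points, one standard deviation
- additions bring no volume worth counting

- beta: change nothing and wait 12 min more
- delta: at 6.0 min take out 90% of the target then present, then wait 12 min
- theta: at 6.0 min add coupling partner, 50.0% of the amount charged, then wait 12 min
- eta: at 6.0 min raise the temperature by 25 K, then wait 12 min

- target, in percent of the starting material first charged, at 6.0 min
- what to do for the largest gain in target; "none" if nothing gains more than 2 percentage points (beta / delta / theta / eta / none)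
- target present, with what was taken out counted in, in percent of the starting material first charged, after delta
- target present, with what was taken out counted in, in percent of the starting material first charged, after eta

Sunday's starting material slows. Its pseudo-first-order constant is 0.132 min⁻¹ over the first reading and 0.0312 min⁻¹ between the last two. By those stretches, 4.20% and then 23.0% of the starting material had gone.

The first chemist says the rate follows [coupling partner], which falls as starting material is used. A straight line through these two points then reaches zero at 28.8%. That is the reach: the share of starting material that one equivalent of coupling partner converts before [coupling partner] is zero. Coupling partner would be the limiting reagent, with something unread taking the rest.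

The second chemist reads the same line as a reversible step nearing equilibrium. Their calls differ on removing target.

By the first view, Sunday's flask has 1.6 percentage points of reach left at the asked time. The missing mass in Sunday's run gives a target loss of 0.0503 min⁻¹. Starting from the forecast's target, delta then gives 22.4%. Adding coupling partner extends the reach by 14 points, but the loss over the wait leaves about 21.1%. This chemist's call is none.

The forecast is the second chemist's: 22.5% now, delta best, 35% after delta and 11% after eta. Its ground: “Removal re-pulls the equilibrium and also protects what was taken out”.

    starting material + coupling partner → target (k = 3.69 M⁻¹ min⁻¹, Ea = 55.0 kJ mol⁻¹)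
    third substrate + coupling partner → third product (k = 8.45 M⁻¹ min⁻¹, Ea = 60.0 kJ mol⁻¹)
    target → over-reaction product (k = 0.0562 min⁻¹, Ea = 107 kJ mol⁻¹)
    second substrate + coupling partner → second product (k = 0.686 M⁻¹ min⁻¹, Ea = 58.0 kJ mol⁻¹)
    (constants at 50 °C)

The flask gives 21.7%, 22.4% after delta, 0% after eta, and the choice none. The reversible reading gave the target at the asked time within tolerance. At 6.00 min this flask holds 9.10% of its coupling partner, which by the reach is 2.6 points of starting material still to convert. Its starting material goes from 72.6% to 69.5% by 60.0 min. With 2.50 equiv of coupling partner and 24% of it left, the reach gives 55.0% converted, and that neighbouring flask has lost 64.7%.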